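Start with the easy step: follow one left-handed and one right-handed substrate molecule in a racemate where the single-handed free catalyst joins each to the partner. Both meet the same catalyst and the same partner, so the two rates stand as s times [left-handed substrate] to [right-handed substrate], as two monomers compete in a copolymer feed, with s a fixed number at a fixed temperature. It follows that, at that temperature, the share left of the left-handed substrate is the share left of the right-handed substrate raised to the power s.

| flask | left-handed substrate | right-handed substrate | partner | protic impurity | free catalyst | temperature | remark | time |
|---|---|---|---|---|---|---|---|---|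
| epsilon | 0.094 M | 0.094 M | 0.154 M | 0.014 M | 14 mM | 52 °C | run made earlier |  |
| delta | 0.21 M | 0.21 M | 0.154 M | 0.014 M | 14 mM | 102 °C | run made earlier |  |
| grey | 0.14 M | 0.14 M | 0.154 M | 0.0140 M | 14 mM | 30 °C |  | 8.0 h |
| violet | 0.14 M | 0.14 M | 0.154 M | 0.0140 M | 14 mM | 90 °C |  | 8.0 h |
| red | 0.14 M | 0.14 M | 0.154 M | 0.0140 M | 14 mM | 120 °C |  | 8.0 h |
| amber | 0.14 M | 0.14 M | 0.154 M | 0.0140 M | 14 mM | 60 °C |  | 8.0 h |

| run | time / min | left-handed product / % | right-handed product / % |
|---|---|---|---|
| epsilon | 10.0 | 7.8 | 0 |
| epsilon | 15.0 | 11.0 | 0.3 |
| epsilon | 25.0 | 19.6 | 0.2 |
| epsilon | 40.0 | 24.4 | 1.2 |
| epsilon | 60.0 | 31.0 | 0.1 |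
| epsilon | 80.0 | 34.2 | 0.7 |
| epsilon | 120 | 40.6 | 0.3 |
| delta | 1.50 | 12.1 | 0 |
| delta | 3.00 | 18.5 | 0 |
| delta | 5.00 | 24.7 | 0.6 |
| delta | 6.00 | 24.0 | 2.0 |
| delta | 8.00 | 26.2 | 1.1 |
| delta | 10.0 | 27.7 | 2.2 |

(scatter of a reading: 1 percentage point)

1. the flask with the highest excess of left-handed product over right-handed product ("all alike" if they lie within 1.5 percentage points) (grey / violet / red / amber / all alike)
2. excess of left-handed product over right-handed product at the end, grey
3. excess of left-handed product over right-handed product at the end, violet
4. excess of left-handed product over right-handed product at the end, red
5. excess of left-handed product over right-handed product at the end, amber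

- free catalyst is single-handed; left-handed substrate and right-handed substrate are mirror images of each other, charged as a racemate, each of them at the stated concentration
- the numbers in the tables scatter with a standard deviation of 1 percentage point
- reactions considered so far: partner + free catalyst + left-handed substrate -> free catalyst + left-handed product; partner + free catalyst + right-handed substrate -> free catalyst + right-handed product; partner + protic impurity -> quenched reagent; free catalyst -> spent catalyst
- an excess is below zero if the other one leads

Each substrate is half of the percentage base. Averaging the delta readings from 5.00 min on, taking each mean as a share of its own substrate and dividing the logarithms of the two shares left gives s = 24.0, a reading that carries the scatter. This s, the selectivity factor, says how many times more readily a left-handed molecule is taken than a right-handed one at equal concentration, here at 102 °C. In the epsilon run, colder and with less substrate charged, the last reading has right-handed product at 0.3 % beside 40.6 % of left-handed, with a scatter of 1 percentage point. So I expect grey, the coldest flask, to lead.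

For red I use this s, though red is hotter, and take two extremes. If red stopped after its first turnovers, each product molecule would be left-handed with chance 96.0 %, an excess (the difference of the two products over their sum) of 92.0 %. If red ran until the partner was gone, the impurity would take 0.0140 M and leave 0.140 M, equal to one substrate charge. The shares consumed then add up to one, so the right-handed rest is one less the left-handed rest x, and the power rule, solved by repeated substitution, puts x at 9.39 %; the excess is then one less twice x, 81.2 %. The excess falls as the left-handed substrate thins, so I put red between these two.

The forecast has grey ahead: grey 98.5 %, amber 94 %, violet 86 %, red 76 %, with the words “Violet and red use all the partner”. Its red lies below my lower extreme.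

The flasks give grey 98.0 %, amber 93.7 %, violet 91.4 % and red 90.2 %, so grey leads.

    partner + free catalyst + left-handed substrate → free catalyst + left-handed product (k = 1.20 /M²/s, Ea = 51.0 kJ/mol)
    partner + free catalyst + right-handed substrate → free catalyst + right-handed product (k = 0.0250 /M²/s, Ea = 71.0 kJ/mol)
    partner + protic impurity → quenched reagent (k = 0.00840 /M/s, Ea = 72.0 kJ/mol)
    free catalyst → spent catalyst (k = 4.40 × 10⁻⁴ /s, Ea = 105 kJ/mol)
    (constants at 90 °C)

After 8.0 h, red holds 35 % of its partner and 41 % of its left-handed substrate, each of its own charge, with free catalyst at 0 %. Taking that rest to the power of one over s gives the right-handed rest, and so an excess of 88.4 % against the simulated 90.2 %. The neighbour of red charged with 0.39 M of partner ends with 6.7 % of its left-handed substrate. The same reckoning gives it 79.6 %, and that flask stands at 82.6 %.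

(The readings come from a simulation with made-up constants; noise was put on by code.)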